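**Retrosynthetic overview**
1. Target 18 ← dibenzyl disulfate 17 ← diol 16 ← fully protected flavonol 15. The oxygens to be sulfated (O3, O7) carry 4-methoxybenzyl groups; those that stay free (O5, O4') carry benzyl groups.
2. Ring C of 15 is cut at C3–C4 and O1–C8a, giving acid chloride 7 (ring A, fluorine on the future C8a) and α-alkoxy ketone 13 (ring B with C2, C3, O3). Rings A and B are bought; ring C is the only ring formed, in step 7.
3. Feature used: in ring A the oxygens O1 (on C8a), O5 and O7 are mutually meta and each ortho or para to C4a, which bears the C4 carbonyl, so each C–O bond can come from displacement of a carbonyl-activated fluoride.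
4. 7 ← 2,6-difluoro-4-hydroxybenzaldehyde: O7 is already in place and the two fluorines are equivalent, so benzyl oxide can give only one isomer. 13 ← N-methoxy-N-methylamide 10 + aryl Grignard reagent 12.

Key step: step 7

Remark: the sulfate monoesters 17 and 18 are drawn, like the target, as free hydrogen sulfates; it is assumed that they are handled as their sodium salts and that the acid form of 18 is released only at the end on a sulfonic acid resin in the cold.

**Step 1**
Reactants: 1 2,6-difluoro-4-hydroxybenzaldehyde; 2 4-methoxybenzyl chloride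
Product: 3 2,6-difluoro-4-[(4-methoxybenzyl)oxy]benzaldehyde
Conditions: K2CO3, Bu4NI (cat.), DMF, rt
Reagents that add atoms: 4-methoxybenzyl chloride (2), COc1ccc(CCl)cc1
Why: Williamson ether synthesis on a phenol made acidic by the para formyl group; the stabilised phenoxide is too weak a nucleophile for fluoride displacement to compete at room temperature.

**Step 2**
Reactants: 3 2,6-difluoro-4-[(4-methoxybenzyl)oxy]benzaldehyde; 4 benzyl alcohol
Product: 5 2-(benzyloxy)-6-fluoro-4-[(4-methoxybenzyl)oxy]benzaldehyde
Conditions: BnOH (1.0 equiv), NaH, THF, 0 °C; added slowly to 3 in THF, 0 °C to rt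
Reagents that add atoms: benzyl alcohol (4), OCc1ccccc1
Why: Nucleophilic aromatic substitution (SNAr) of a fluorine ortho to the formyl group, which takes up the charge of the Meisenheimer complex; the two fluorines are equivalent, so only one monoether can form, and the new ortho alkoxy group donates into the aldehyde and slows a second displacement.

**Step 3**
Reactants: 5 2-(benzyloxy)-6-fluoro-4-[(4-methoxybenzyl)oxy]benzaldehyde
Product: 6 2-(benzyloxy)-6-fluoro-4-[(4-methoxybenzyl)oxy]benzoic acid
Conditions: NaClO2, NaH2PO4, 2-methyl-2-butene (excess), t-BuOH/THF/H2O, 0 °C to rt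
Reagents that add atoms: sodium chlorite, [Na+].[O-]Cl=O
Why: Pinnick oxidation turns the aldehyde into the acid under buffered, mildly acidic conditions that leave both benzylic ethers intact, and the alkene in excess traps hypochlorous acid before it can chlorinate the electron-rich ring.

**Step 4**
Reactants: 6 2-(benzyloxy)-6-fluoro-4-[(4-methoxybenzyl)oxy]benzoic acid
Product: 7 2-(benzyloxy)-6-fluoro-4-[(4-methoxybenzyl)oxy]benzoyl chloride
Conditions: 1-chloro-N,N,2-trimethylprop-1-en-1-amine (1.05 equiv), CH2Cl2, 0 °C to rt; concentrated under high vacuum, used crude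
Reagents that add atoms: 1-chloro-N,N,2-trimethylprop-1-en-1-amine, CC(C)=C(Cl)N(C)C
Why: Acid chloride formation with an α-chloroenamine runs under neutral conditions and gives only a neutral amide beside the product, so no hydrogen chloride is set free that could cleave the acid-labile 4-methoxybenzyl ether.

**Step 5**
Reactants: 8 4-methoxybenzyl alcohol; 9 2-chloro-N-methoxy-N-methylacetamide
Product: 10 N-methoxy-N-methyl-2-[(4-methoxybenzyl)oxy]acetamide
Conditions: NaH, THF, 0 °C; then 9, Bu4NI (cat.), 0 °C to rt
Reagents that add atoms: none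
Why: Williamson ether synthesis in which SN2 displacement of the carbonyl-activated α-chloride by the alkoxide is fast, while the N-methoxy-N-methylamide carbonyl resists attack by alkoxide.

**Step 6**
Reactants: 11 1-(benzyloxy)-4-bromobenzene; 10 N-methoxy-N-methyl-2-[(4-methoxybenzyl)oxy]acetamide
Product: 13 1-[4-(benzyloxy)phenyl]-2-[(4-methoxybenzyl)oxy]ethan-1-one, via 4-(benzyloxy)phenylmagnesium bromide 12 (not isolated)
Conditions: Mg, I2 (cat.), THF, 50 °C; then 10, THF, 0 °C; aq. NH4Cl
Reagents that add atoms: none
Why: Weinreb ketone synthesis, in which the aryl Grignard reagent adds once to the N-methoxy-N-methylamide and the magnesium chelate of the tetrahedral adduct holds until work-up, so that no tertiary alcohol forms.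

**Step 7**
Reactants: 13 1-[4-(benzyloxy)phenyl]-2-[(4-methoxybenzyl)oxy]ethan-1-one; 7 2-(benzyloxy)-6-fluoro-4-[(4-methoxybenzyl)oxy]benzoyl chloride
Product: 15 5-(benzyloxy)-2-[4-(benzyloxy)phenyl]-3,7-bis[(4-methoxybenzyl)oxy]-4H-chromen-4-one (5,4'-di-O-benzyl-3,7-di-O-(4-methoxybenzyl)kaempferol), via fluoroaryl 1,3-diketone 14 (not isolated)
Conditions: LiN(SiMe3)2 (2.1 equiv), THF, −78 °C; then 7, −78 °C to rt; then DMF, 80 °C
Reagents that add atoms: none
Why: LiN(SiMe3)2 turns 13 into its chelated lithium enolate, which attacks the acid chloride at carbon (Claisen-type C-acylation, forming C3–C4), and the second equivalent of base at once deprotonates the 2-alkoxy-1,3-diketone 14 to its enolate, which shields it from a second acylation. On heating in DMF the lithium chelate loosens, rotation about C3–C4 brings the enolate oxygen on the ring B side to C8a, and it adds there to give a Meisenheimer complex whose charge passes through C4a into the C4 carbonyl, after which fluoride leaves as LiF and O1–C8a is formed. The closest known reaction type is the acylation of enolates or enamines with 2-fluorobenzoyl chlorides followed by intramolecular SNAr, as used for chromones and 4-quinolones. Ring C closes by a six-membered addition–elimination, formally 6-endo-trig because O1 adds to C8a as the β-carbon of the C8a=C4a–C4=O unit; no stereocenter is formed. The step needs C- over O-acylation, which the lithium counter-ion in THF at −78 °C should favour, and closure at C8a only, which is secured because a single fluorine is left and only the oxygen on the ring B side can reach it through a six-membered transition state. The ethers at C5 and C7 are meta to C8a and put no electron density on the carbons that carry the negative charge, so the displacement should stay feasible on this oxygen-rich ring.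

**Step 8**
Reactants: 15 5-(benzyloxy)-2-[4-(benzyloxy)phenyl]-3,7-bis[(4-methoxybenzyl)oxy]-4H-chromen-4-one
Product: 16 5-(benzyloxy)-2-[4-(benzyloxy)phenyl]-3,7-dihydroxy-4H-chromen-4-one (5,4'-di-O-benzylkaempferol)
Conditions: CF3CO2H, anisole (excess), CH2Cl2, 0 °C
Reagents that add atoms: none
Why: Acidolysis of the two 4-methoxybenzyl ethers through the stabilised 4-methoxybenzyl cation, which anisole traps by Friedel–Crafts alkylation; the plain benzyl ethers ionise far more slowly and should stay.

**Step 9**
Reactants: 16 5-(benzyloxy)-2-[4-(benzyloxy)phenyl]-3,7-dihydroxy-4H-chromen-4-one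
Product: 17 5-(benzyloxy)-2-[4-(benzyloxy)phenyl]-4-oxo-4H-chromene-3,7-diyl bis(hydrogen sulfate)
Conditions: SO3·pyridine (excess), pyridine, 50 °C; then aq. NaHCO3, reversed-phase (C18) chromatography
Reagents that add atoms: sulfur trioxide–pyridine complex, O=S(=O)([O-])[n+]1ccccc1
Why: O-sulfonation (sulfation) of hydroxyl groups by the SO3–amine complex; only O3 and O7 are free, so the protecting-group pattern fixes where the two sulfates go, and an excess of reagent can drive the hydrogen-bonded 3-hydroxyl to completion.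

**Step 10**
Reactants: 17 5-(benzyloxy)-2-[4-(benzyloxy)phenyl]-4-oxo-4H-chromene-3,7-diyl bis(hydrogen sulfate)
Product: 18 kaempferol 3,7-di-O-sulfate
Conditions: H2 (1 atm), Pd/C, MeOH/H2O, rt; then sulfonic acid resin (H+ form), 0 °C, freeze-drying
Reagents that add atoms: none
Why: Catalytic hydrogenolysis of the two benzyl aryl ethers over palladium on carbon; sulfate monoester anions are inert to these conditions and the C2=C3 bond of the flavonol should not be reduced at atmospheric pressure.

**Compound list**
1 | 2,6-difluoro-4-hydroxybenzaldehyde | O=Cc1c(F)cc(O)cc1F | starting material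
2 | 4-methoxybenzyl chloride | COc1ccc(CCl)cc1 | starting material
3 | 2,6-difluoro-4-[(4-methoxybenzyl)oxy]benzaldehyde | O=Cc1c(F)cc(OCc2ccc(OC)cc2)cc1F | intermediate
4 | benzyl alcohol | OCc1ccccc1 | starting material
5 | 2-(benzyloxy)-6-fluoro-4-[(4-methoxybenzyl)oxy]benzaldehyde | O=Cc1c(F)cc(OCc2ccc(OC)cc2)cc1OCc1ccccc1 | intermediate
6 | 2-(benzyloxy)-6-fluoro-4-[(4-methoxybenzyl)oxy]benzoic acid | OC(=O)c1c(F)cc(OCc2ccc(OC)cc2)cc1OCc1ccccc1 | intermediate
7 | 2-(benzyloxy)-6-fluoro-4-[(4-methoxybenzyl)oxy]benzoyl chloride | O=C(Cl)c1c(F)cc(OCc2ccc(OC)cc2)cc1OCc1ccccc1 | intermediate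
8 | 4-methoxybenzyl alcohol | COc1ccc(CO)cc1 | starting material
9 | 2-chloro-N-methoxy-N-methylacetamide | CON(C)C(=O)CCl | starting material
10 | N-methoxy-N-methyl-2-[(4-methoxybenzyl)oxy]acetamide | CON(C)C(=O)COCc1ccc(OC)cc1 | intermediate
11 | 1-(benzyloxy)-4-bromobenzene | Brc1ccc(OCc2ccccc2)cc1 | starting material
12 | 4-(benzyloxy)phenylmagnesium bromide | Br[Mg]c1ccc(OCc2ccccc2)cc1 | intermediate
13 | 1-[4-(benzyloxy)phenyl]-2-[(4-methoxybenzyl)oxy]ethan-1-one | O=C(COCc1ccc(OC)cc1)c1ccc(OCc2ccccc2)cc1 | intermediate
14 | 1-[2-(benzyloxy)-6-fluoro-4-[(4-methoxybenzyl)oxy]phenyl]-3-[4-(benzyloxy)phenyl]-2-[(4-methoxybenzyl)oxy]propane-1,3-dione (present in the flask as its lithium enolate) | O=C(c1c(F)cc(OCc2ccc(OC)cc2)cc1OCc1ccccc1)C(OCc1ccc(OC)cc1)C(=O)c1ccc(OCc2ccccc2)cc1 | intermediate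
15 | 5-(benzyloxy)-2-[4-(benzyloxy)phenyl]-3,7-bis[(4-methoxybenzyl)oxy]-4H-chromen-4-one | O=c1c(OCc2ccc(OC)cc2)c(-c2ccc(OCc3ccccc3)cc2)oc2cc(OCc3ccc(OC)cc3)cc(OCc3ccccc3)c12 | intermediate
16 | 5-(benzyloxy)-2-[4-(benzyloxy)phenyl]-3,7-dihydroxy-4H-chromen-4-one | O=c1c(O)c(-c2ccc(OCc3ccccc3)cc2)oc2cc(O)cc(OCc3ccccc3)c12 | intermediate
17 | 5-(benzyloxy)-2-[4-(benzyloxy)phenyl]-4-oxo-4H-chromene-3,7-diyl bis(hydrogen sulfate) | O=c1c(OS(=O)(=O)O)c(-c2ccc(OCc3ccccc3)cc2)oc2cc(OS(=O)(=O)O)cc(OCc3ccccc3)c12 | intermediate
18 | kaempferol 3,7-di-O-sulfate [5-hydroxy-2-(4-hydroxyphenyl)-4-oxo-4H-chromene-3,7-diyl bis(hydrogen sulfate)] | O=c1c(OS(=O)(=O)O)c(-c2ccc(O)cc2)oc2cc(OS(=O)(=O)O)cc(O)c12 | target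

**Totals**
Total step count: 10. Longest linear sequence: 8 steps (steps 1, 2, 3, 4, 7, 8, 9, 10).

**Steps most likely to fail**

Step 7. Acylation may take place at the enolate oxygen, or at the amide base, because the 2,6-disubstituted acid chloride is hindered. The ring closure may also stall if the lithium chelate does not open. The fallback is an aldol–oxidation–SNAr sequence that sets out from 13 (with aldehyde 5 from step 2) and comes back at 15. The lithium enolate of 13 (LiN(SiMe3)2, THF, −78 °C) is added to the less hindered aldehyde 5 in an aldol addition. This should give 3-[2-(benzyloxy)-6-fluoro-4-[(4-methoxybenzyl)oxy]phenyl]-1-[4-(benzyloxy)phenyl]-3-hydroxy-2-[(4-methoxybenzyl)oxy]propan-1-one F1 as a mixture of diastereomers, which is of no consequence. Dess–Martin periodinane (NaHCO3, CH2Cl2) oxidises it to diketone 14, now isolated. K2CO3 in DMF at 90 °C then closes ring C by SNAr to 15.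

Step 9. Sulfation of the hindered, hydrogen-bonded 3-hydroxyl may stay incomplete, or the enol sulfate may hydrolyse during work-up. The fallback uses protected sulfate diesters; it sets out from 16 and comes back at 17. Diol 16 is treated with 2,2,2-trichloroethyl chlorosulfate, Et3N and 4-(dimethylamino)pyridine in THF. This should give the neutral, chromatographable 5-(benzyloxy)-2-[4-(benzyloxy)phenyl]-4-oxo-4H-chromene-3,7-diyl bis(2,2,2-trichloroethyl sulfate) F2. Zn dust and HCO2NH4 in MeOH then remove both trichloroethyl groups by reductive β-elimination without touching the benzyl ethers, giving 17 as its ammonium salt.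

Step 2. Both fluorines may be displaced, or the benzyl oxide may transfer hydride to the aldehyde (Cannizzaro-type or Meerwein–Ponndorf–Verley-type reduction). The fallback oxidises first and substitutes on an ester; it sets out from 3 and comes back at 6. Pinnick oxidation of 3 gives 2,6-difluoro-4-[(4-methoxybenzyl)oxy]benzoic acid F3. Benzyl bromide and K2CO3 in DMF give benzyl 2,6-difluoro-4-[(4-methoxybenzyl)oxy]benzoate F4. NaOCH2Ph in THF displaces one ortho fluorine, and ester exchange with the same alkoxide is degenerate, so the product should be benzyl 2-(benzyloxy)-6-fluoro-4-[(4-methoxybenzyl)oxy]benzoate F5. LiOH in THF/MeOH/H2O at 50 °C saponifies it to acid 6.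

**Further compounds**
F1 | step 7 | 3-[2-(benzyloxy)-6-fluoro-4-[(4-methoxybenzyl)oxy]phenyl]-1-[4-(benzyloxy)phenyl]-3-hydroxy-2-[(4-methoxybenzyl)oxy]propan-1-one | O=C(c1ccc(OCc2ccccc2)cc1)C(OCc1ccc(OC)cc1)C(O)c1c(F)cc(OCc2ccc(OC)cc2)cc1OCc1ccccc1
F2 | step 9 | 5-(benzyloxy)-2-[4-(benzyloxy)phenyl]-4-oxo-4H-chromene-3,7-diyl bis(2,2,2-trichloroethyl sulfate) | O=c1c(OS(=O)(=O)OCC(Cl)(Cl)Cl)c(-c2ccc(OCc3ccccc3)cc2)oc2cc(OS(=O)(=O)OCC(Cl)(Cl)Cl)cc(OCc3ccccc3)c12
F3 | step 2 | 2,6-difluoro-4-[(4-methoxybenzyl)oxy]benzoic acid | OC(=O)c1c(F)cc(OCc2ccc(OC)cc2)cc1F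
F4 | step 2 | benzyl 2,6-difluoro-4-[(4-methoxybenzyl)oxy]benzoate | O=C(OCc1ccccc1)c1c(F)cc(OCc2ccc(OC)cc2)cc1F
F5 | step 2 | benzyl 2-(benzyloxy)-6-fluoro-4-[(4-methoxybenzyl)oxy]benzoate | O=C(OCc1ccccc1)c1c(F)cc(OCc2ccc(OC)cc2)cc1OCc1ccccc1
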